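**Retrosynthetic overview**

1. The target is robinetinidol-(4β→8)-epigallocatechin. Rings A (benzo), C (pyran) and B (pyrogallol) are the upper flavan; rings D (benzo), F (pyran) and E (pyrogallol) are the lower flavan; flavan numbering is used within each unit.
2. Last disconnections: the nine benzyl ethers (H2), then the C4(ring C)–C8(ring D) bond. The C8 aryllithium of the lower unit adds to the C4 ketone of protected (+)-dihydrorobinetin; the carbinol is ionised and reduced, with hydride entering anti to O3 (3,4-cis).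
3. Lower unit: ring F is closed at C2–C3 by an internal redox cascade on an arylidene acetoacetate of a ring D aldehyde: a 1,5-hydride shift from the O1-bound CH2 of ring E to C4, then addition of the C3 enolate to the C2 oxocarbenium ion.
4. Enabling feature: the C2–H bond is both α to O1 and benzylic to the trialkoxy ring E, hence hydridic, and lies 1,5 to C4 across O1–C8a–C4a of ring D. A bromine at C8 presses that CH2 toward C4 and later is the site of lithiation.
5. After ring closure the ester is cut off, the C3 acetyl becomes the C3 oxygen (Baeyer–Villiger), and hydrogenation of the C3 ketone with dynamic kinetic resolution sets 2R,3R. Ring order: D and E are bought aromatic, F is formed in step 5, A/B/C come intact from dihydrorobinetin.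

Key step: step 5

Remark: (+)-dihydrorobinetin (2R,3R) is taken as a purchasable natural flavanonol (chiral pool), and the ruthenium catalyst of step 10 is written in the enantiomeric series expected, by analogy only, to give the 2R,3R alcohol; its mirror image would be used if the sense proved opposite.

**Route**

Step 1
Reactants: 1 2,4,6-trihydroxybenzaldehyde
Product: 2 2,4-bis(benzyloxy)-6-hydroxybenzaldehyde
Conditions: BnBr (2.1 equiv), K2CO3 (2.1 equiv), DMF, 0 to 25 °C
Reagents that add atoms: benzyl bromide, BrCc1ccccc1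
Why: Williamson etherification: the para hydroxyl and one ortho hydroxyl are benzylated, while the second ortho hydroxyl, tied to the aldehyde by a hydrogen bond, should remain free under stoichiometric control.

Step 2
Reactants: 2 2,4-bis(benzyloxy)-6-hydroxybenzaldehyde
Product: 3 4,6-bis(benzyloxy)-3-bromo-2-hydroxybenzaldehyde
Conditions: N-bromosuccinimide (1.0 equiv), CH2Cl2, −20 to 0 °C
Reagents that add atoms: N-bromosuccinimide, O=C1CCC(=O)N1Br
Why: Electrophilic aromatic bromination: bromine should enter ortho to the free hydroxyl (para to a benzyloxy group and less hindered than the position between the two benzyloxy groups), the usual site of substitution in 2-hydroxy-4,6-dialkoxyaryl carbonyl compounds, and this carbon becomes C8 of ring D.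

Step 3
Reactants: 3 4,6-bis(benzyloxy)-3-bromo-2-hydroxybenzaldehyde; 4 [3,4,5-tris(benzyloxy)phenyl]methanol
Product: 5 4,6-bis(benzyloxy)-3-bromo-2-{[3,4,5-tris(benzyloxy)phenyl]methoxy}benzaldehyde
Conditions: PPh3 (1.3 equiv), diisopropyl azodicarboxylate (1.3 equiv), THF, 0 to 25 °C
Reagents that add atoms: none
Why: Mitsunobu etherification: the acidic hydrogen-bonded phenol is alkylated by the primary benzylic alcohol under neutral conditions, which places the future C2 and ring E on O1 next to the bromine.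

Step 4
Reactants: 5 4,6-bis(benzyloxy)-3-bromo-2-{[3,4,5-tris(benzyloxy)phenyl]methoxy}benzaldehyde; 6 prop-2-enyl 3-oxobutanoate (allyl acetoacetate)
Product: 7 prop-2-enyl 2-acetyl-3-(4,6-bis(benzyloxy)-3-bromo-2-{[3,4,5-tris(benzyloxy)phenyl]methoxy}phenyl)prop-2-enoate (E/Z mixture)
Conditions: piperidine (0.2 equiv), AcOH (0.2 equiv), toluene, reflux with azeotropic removal of water
Reagents that add atoms: none
Why: Knoevenagel condensation: the piperidinium acetate-catalysed condensation gives the arylidene β-keto ester, a two-point-binding acceptor whose acetyl group is the latent C3 oxygen; the double-bond geometry is of no consequence.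

Step 5
Reactants: 7 prop-2-enyl 2-acetyl-3-(4,6-bis(benzyloxy)-3-bromo-2-{[3,4,5-tris(benzyloxy)phenyl]methoxy}phenyl)prop-2-enoate
Product: 9 prop-2-enyl 3-acetyl-5,7-bis(benzyloxy)-8-bromo-2-[3,4,5-tris(benzyloxy)phenyl]chromane-3-carboxylate (racemic; both C3 epimers), via oxocarbenium enolate zwitterion 8 (not isolated)
Conditions: Sc(OTf)3 (10 mol%), ClCH2CH2Cl, 80 °C
Reagents that add atoms: none
Why: Scandium triflate chelates the β-keto ester of 7 and a hydride moves from the O1-bound CH2 (future C2) to C4 (1,5-hydride shift), which gives zwitterion 8, an aryloxocarbenium ion at C2 joined to a scandium-bound β-keto ester enolate at C3; the enolate carbon then adds to the oxocarbenium carbon (Mannich-type C–C bond formation), so that ring F closes through the C2–C3 bond. The closest known reaction type is the Lewis-acid-catalysed internal redox reaction (hydride shift/cyclization, the oxygen counterpart of the tert-amino effect) by which ortho-(benzyloxy)arylidene 1,3-dicarbonyl compounds give 2-arylchromans. Ring F closes in a 6-(enolexo)-endo-trig mode with respect to the O1=C2 oxocarbenium bond. C2 and the quaternary C3 form without control and none is asked for: C3 loses its ester in step 6 and becomes a carbonyl carbon in step 9, and C2 is equilibrated and set in step 10. The selectivity needed is that of the hydride donor, the O1-bound CH2 of ring E against the C5 benzyloxy CH2 that is also ortho to the arylidene: the three alkoxy groups of ring E make the former the better hydride donor and stabilise its oxocarbenium ion, and the C8 bromine on the other side of O1 presses that CH2 toward C4, while the C5 benzyl group can turn away toward C6–H. The ring D ethers lower the electrophilicity of C4, which is offset by the two ortho substituents twisting the arylidene out of conjugation so that the C4 p-lobe points at the ortho CH2 groups.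

Step 6
Reactants: 9 prop-2-enyl 3-acetyl-5,7-bis(benzyloxy)-8-bromo-2-[3,4,5-tris(benzyloxy)phenyl]chromane-3-carboxylate
Product: 11 1-{5,7-bis(benzyloxy)-8-bromo-2-[3,4,5-tris(benzyloxy)phenyl]chroman-3-yl}ethanone (racemic; both C3 epimers), via β-keto acid 10 (not isolated)
Conditions: Pd(PPh3)4 (5 mol%), morpholine (3 equiv), THF, 25 then 50 °C
Reagents that add atoms: none
Why: Tsuji–Trost deallylation: zerovalent palladium transfers the allyl group to morpholine and the freed β-keto acid loses CO2 on warming under nearly neutral conditions that do not open ring F; C3 is reprotonated without control, which is harmless because C3 becomes a carbonyl carbon in step 9.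

Step 7
Reactants: 11 1-{5,7-bis(benzyloxy)-8-bromo-2-[3,4,5-tris(benzyloxy)phenyl]chroman-3-yl}ethanone
Product: 12 5,7-bis(benzyloxy)-8-bromo-2-[3,4,5-tris(benzyloxy)phenyl]chroman-3-yl acetate (racemic; both C3 epimers)
Conditions: mCPBA (2 equiv), CH2Cl2, 0 to 25 °C, dark
Reagents that add atoms: meta-chloroperbenzoic acid, OOC(=O)c1cccc(Cl)c1
Why: Baeyer–Villiger oxidation: the secondary ring carbon C3 migrates in preference to methyl and with retention, so the acetyl group is exchanged for the C3 oxygen.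

Step 8
Reactants: 12 5,7-bis(benzyloxy)-8-bromo-2-[3,4,5-tris(benzyloxy)phenyl]chroman-3-yl acetate
Product: 13 5,7-bis(benzyloxy)-8-bromo-2-[3,4,5-tris(benzyloxy)phenyl]chroman-3-ol (racemic; both C3 epimers)
Conditions: K2CO3 (0.2 equiv), MeOH/THF, 25 °C
Reagents that add atoms: none
Why: Base-catalysed transesterification (methanolysis) of the acetate; with no carbonyl group left next to C3 there is no path for β-elimination of the O1 phenoxide.

Step 9
Reactants: 13 5,7-bis(benzyloxy)-8-bromo-2-[3,4,5-tris(benzyloxy)phenyl]chroman-3-ol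
Product: 14 5,7-bis(benzyloxy)-8-bromo-2-[3,4,5-tris(benzyloxy)phenyl]chroman-3-one (racemic)
Conditions: Dess–Martin periodinane (1.5 equiv), CH2Cl2, 25 °C
Reagents that add atoms: none
Why: Dess–Martin oxidation of the secondary alcohol; both C3 epimers converge on one ketone, in which C2 is α to the carbonyl group and thereby configurationally labile.

Step 10
Reactants: 14 5,7-bis(benzyloxy)-8-bromo-2-[3,4,5-tris(benzyloxy)phenyl]chroman-3-one
Product: 15 (2R,3R)-5,7-bis(benzyloxy)-8-bromo-2-[3,4,5-tris(benzyloxy)phenyl]chroman-3-ol (2,3-cis)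
Conditions: RuCl2[(S)-xylbinap][(S)-daipen] (1 mol%), t-BuOK (10 mol%), H2 (10 atm), toluene/i-PrOH, 25 °C
Reagents that add atoms: none
Why: Noyori-type asymmetric hydrogenation with dynamic kinetic resolution: t-BuOK equilibrates C2 (α to the ketone, benzylic and α to O1) through the enolate while the chiral ruthenium hydride reduces one enantiomer faster and delivers hydride anti to the C2 aryl group, as in the cis-selective hydrogenation of racemic 2-arylcycloalkanones, so that C2 and C3 are set together as 2R,3R.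

Step 11
Reactants: 15 (2R,3R)-5,7-bis(benzyloxy)-8-bromo-2-[3,4,5-tris(benzyloxy)phenyl]chroman-3-ol
Product: 16 {[(2R,3R)-5,7-bis(benzyloxy)-8-bromo-2-[3,4,5-tris(benzyloxy)phenyl]chroman-3-yl]oxy}(tert-butyl)dimethylsilane
Conditions: TBSOTf (1.5 equiv), 2,6-lutidine (2 equiv), CH2Cl2, 0 °C
Reagents that add atoms: tert-butyldimethylsilyl trifluoromethanesulfonate, CC(C)(C)[Si](C)(C)OS(=O)(=O)C(F)(F)F
Why: Silylation of the hindered axial C3 hydroxyl with the silyl triflate, to mask it for the organolithium step.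

Step 12
Reactants: 17 (+)-dihydrorobinetin, (2R,3R)-3,7-dihydroxy-2-(3,4,5-trihydroxyphenyl)chroman-4-one
Product: 18 (2R,3R)-7-(benzyloxy)-3-hydroxy-2-[3,4,5-tris(benzyloxy)phenyl]chroman-4-one
Conditions: BnBr (4.4 equiv), K2CO3 (4.4 equiv), DMF, 0 to 25 °C, under N2
Reagents that add atoms: benzyl bromide, BrCc1ccccc1
Why: Williamson etherification of the four phenols under carbonate conditions that leave the C3 alcohol free; low temperature and exclusion of air limit base-induced ring opening at C2 and dehydrogenation, and the 2R,3R centres of the natural flavanonol are carried on unchanged.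

Step 13
Reactants: 18 (2R,3R)-7-(benzyloxy)-3-hydroxy-2-[3,4,5-tris(benzyloxy)phenyl]chroman-4-one
Product: 19 (2R,3R)-7-(benzyloxy)-3-[(tert-butyldimethylsilyl)oxy]-2-[3,4,5-tris(benzyloxy)phenyl]chroman-4-one
Conditions: TBSCl (1.5 equiv), imidazole (3 equiv), DMF, 25 °C
Reagents that add atoms: tert-butyldimethylsilyl chloride, CC(C)(C)[Si](C)(C)Cl
Why: Silylation of the C3 alcohol with TBSCl and imidazole, conditions too mild to enolise the ketone.

Step 14
Reactants: 16 {[(2R,3R)-5,7-bis(benzyloxy)-8-bromo-2-[3,4,5-tris(benzyloxy)phenyl]chroman-3-yl]oxy}(tert-butyl)dimethylsilane; 19 (2R,3R)-7-(benzyloxy)-3-[(tert-butyldimethylsilyl)oxy]-2-[3,4,5-tris(benzyloxy)phenyl]chroman-4-one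
Product: 21 (2R,3R)-7-(benzyloxy)-3-[(tert-butyldimethylsilyl)oxy]-4-{(2R,3R)-5,7-bis(benzyloxy)-3-[(tert-butyldimethylsilyl)oxy]-2-[3,4,5-tris(benzyloxy)phenyl]chroman-8-yl}-2-[3,4,5-tris(benzyloxy)phenyl]chroman-4-ol (either C4 epimer), via aryllithium 20 (not isolated)
Conditions: t-BuLi (2.0 equiv), THF, −78 °C; then 19, −78 to −40 °C; then H2O
Reagents that add atoms: none
Why: Bromine–lithium exchange at C8 of ring D and 1,2-addition of the aryllithium to the C4 ketone; the new carbinol centre may form as either epimer because it is ionised in the next step.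

Step 15
Reactants: 21 the tertiary alcohol of step 14
Product: 23 (2R,3S,4R)-7-(benzyloxy)-3-[(tert-butyldimethylsilyl)oxy]-4-{(2R,3R)-5,7-bis(benzyloxy)-3-[(tert-butyldimethylsilyl)oxy]-2-[3,4,5-tris(benzyloxy)phenyl]chroman-8-yl}-2-[3,4,5-tris(benzyloxy)phenyl]chromane (3,4-cis), via flavan-4-yl cation 22 (not isolated)
Conditions: Bu3SnH (5 equiv), CF3CO2H (10 equiv), CH2Cl2, 0 °C
Reagents that add atoms: none
Why: Ionic hydrogenation: CF3CO2H ionises the doubly benzylic tertiary alcohol to the 4-arylflavan-4-yl cation and Bu3SnH transfers hydride to C4 on the face anti to the C3 silyloxy group, the facial preference that nucleophiles show toward 2,3-trans flavan-4-yl cations, which leaves ring D cis to O3 (4R).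

Step 16
Reactants: 23 the bis-silyl nona-O-benzyl dimer of step 15
Product: 24 (2R,3S,4R)-7-(benzyloxy)-4-{(2R,3R)-5,7-bis(benzyloxy)-3-hydroxy-2-[3,4,5-tris(benzyloxy)phenyl]chroman-8-yl}-2-[3,4,5-tris(benzyloxy)phenyl]chroman-3-ol
Conditions: HF·pyridine, THF, 0 to 25 °C
Reagents that add atoms: none
Why: Fluoride-induced cleavage of both secondary silyl ethers under conditions that leave the benzyl ethers and the interflavan bond of the 5-deoxy upper unit intact.

Step 17
Reactants: 24 the nona-O-benzyl dimer of step 16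
Product: 25 CNP0275321.4, robinetinidol-(4β→8)-epigallocatechin, (2R,3S,4R)-4-[(2R,3R)-3,5,7-trihydroxy-2-(3,4,5-trihydroxyphenyl)chroman-8-yl]-2-(3,4,5-trihydroxyphenyl)chromane-3,7-diol
Conditions: H2 (1 atm), Pd(OH)2/C, THF/MeOH/H2O, 25 °C
Reagents that add atoms: none
Why: Catalytic hydrogenolysis of the nine benzyl ethers under neutral conditions; no stereocenter is touched.

**Compound list**

1 | 2,4,6-trihydroxybenzaldehyde | O=Cc1c(O)cc(O)cc1O | starting material
2 | 2,4-bis(benzyloxy)-6-hydroxybenzaldehyde | O=Cc1c(O)cc(OCc2ccccc2)cc1OCc1ccccc1 | intermediate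
3 | 4,6-bis(benzyloxy)-3-bromo-2-hydroxybenzaldehyde | O=Cc1c(O)c(Br)c(OCc2ccccc2)cc1OCc1ccccc1 | intermediate
4 | [3,4,5-tris(benzyloxy)phenyl]methanol | OCc1cc(OCc2ccccc2)c(OCc2ccccc2)c(OCc2ccccc2)c1 | starting material
5 | 4,6-bis(benzyloxy)-3-bromo-2-{[3,4,5-tris(benzyloxy)phenyl]methoxy}benzaldehyde | O=Cc1c(OCc2cc(OCc3ccccc3)c(OCc3ccccc3)c(OCc3ccccc3)c2)c(Br)c(OCc2ccccc2)cc1OCc1ccccc1 | intermediate
6 | prop-2-enyl 3-oxobutanoate (allyl acetoacetate) | CC(=O)CC(=O)OCC=C | starting material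
7 | prop-2-enyl 2-acetyl-3-(4,6-bis(benzyloxy)-3-bromo-2-{[3,4,5-tris(benzyloxy)phenyl]methoxy}phenyl)prop-2-enoate (E/Z mixture) | CC(=O)C(=Cc1c(OCc2cc(OCc3ccccc3)c(OCc3ccccc3)c(OCc3ccccc3)c2)c(Br)c(OCc2ccccc2)cc1OCc1ccccc1)C(=O)OCC=C | intermediate
8 | zwitterion: aryloxocarbenium ion at C2 and β-keto ester enolate at C3, C4 reduced to CH2 (drawn without scandium) | CC([O-])=C(Cc1c([O+]=Cc2cc(OCc3ccccc3)c(OCc3ccccc3)c(OCc3ccccc3)c2)c(Br)c(OCc2ccccc2)cc1OCc1ccccc1)C(=O)OCC=C | intermediate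
9 | prop-2-enyl 3-acetyl-5,7-bis(benzyloxy)-8-bromo-2-[3,4,5-tris(benzyloxy)phenyl]chromane-3-carboxylate (racemic; both C3 epimers) | CC(=O)C1(C(=O)OCC=C)Cc2c(OCc3ccccc3)cc(OCc3ccccc3)c(Br)c2OC1c1cc(OCc2ccccc2)c(OCc2ccccc2)c(OCc2ccccc2)c1 | intermediate
10 | 3-acetyl-5,7-bis(benzyloxy)-8-bromo-2-[3,4,5-tris(benzyloxy)phenyl]chromane-3-carboxylic acid (racemic; formed as its morpholinium salt) | CC(=O)C1(C(=O)O)Cc2c(OCc3ccccc3)cc(OCc3ccccc3)c(Br)c2OC1c1cc(OCc2ccccc2)c(OCc2ccccc2)c(OCc2ccccc2)c1 | intermediate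
11 | 1-{5,7-bis(benzyloxy)-8-bromo-2-[3,4,5-tris(benzyloxy)phenyl]chroman-3-yl}ethanone (racemic; both C3 epimers) | CC(=O)C1Cc2c(OCc3ccccc3)cc(OCc3ccccc3)c(Br)c2OC1c1cc(OCc2ccccc2)c(OCc2ccccc2)c(OCc2ccccc2)c1 | intermediate
12 | 5,7-bis(benzyloxy)-8-bromo-2-[3,4,5-tris(benzyloxy)phenyl]chroman-3-yl acetate (racemic; both C3 epimers) | CC(=O)OC1Cc2c(OCc3ccccc3)cc(OCc3ccccc3)c(Br)c2OC1c1cc(OCc2ccccc2)c(OCc2ccccc2)c(OCc2ccccc2)c1 | intermediate
13 | 5,7-bis(benzyloxy)-8-bromo-2-[3,4,5-tris(benzyloxy)phenyl]chroman-3-ol (racemic; both C3 epimers) | OC1Cc2c(OCc3ccccc3)cc(OCc3ccccc3)c(Br)c2OC1c1cc(OCc2ccccc2)c(OCc2ccccc2)c(OCc2ccccc2)c1 | intermediate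
14 | 5,7-bis(benzyloxy)-8-bromo-2-[3,4,5-tris(benzyloxy)phenyl]chroman-3-one (racemic) | O=C1Cc2c(OCc3ccccc3)cc(OCc3ccccc3)c(Br)c2OC1c1cc(OCc2ccccc2)c(OCc2ccccc2)c(OCc2ccccc2)c1 | intermediate
15 | (2R,3R)-5,7-bis(benzyloxy)-8-bromo-2-[3,4,5-tris(benzyloxy)phenyl]chroman-3-ol | Brc1c(OCc2ccccc2)cc(OCc2ccccc2)c2c1O[C@H](c1cc(OCc3ccccc3)c(OCc3ccccc3)c(OCc3ccccc3)c1)[C@H](O)C2 | intermediate
16 | {[(2R,3R)-5,7-bis(benzyloxy)-8-bromo-2-[3,4,5-tris(benzyloxy)phenyl]chroman-3-yl]oxy}(tert-butyl)dimethylsilane | Brc1c(OCc2ccccc2)cc(OCc2ccccc2)c2c1O[C@H](c1cc(OCc3ccccc3)c(OCc3ccccc3)c(OCc3ccccc3)c1)[C@H](O[Si](C)(C)C(C)(C)C)C2 | intermediate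
17 | (+)-dihydrorobinetin, (2R,3R)-3,7-dihydroxy-2-(3,4,5-trihydroxyphenyl)chroman-4-one | Oc1ccc2c(c1)O[C@H](c1cc(O)c(O)c(O)c1)[C@@H](O)C2=O | starting material
18 | (2R,3R)-7-(benzyloxy)-3-hydroxy-2-[3,4,5-tris(benzyloxy)phenyl]chroman-4-one | c1ccccc1COc1ccc2c(c1)O[C@H](c1cc(OCc3ccccc3)c(OCc3ccccc3)c(OCc3ccccc3)c1)[C@@H](O)C2=O | intermediate
19 | (2R,3R)-7-(benzyloxy)-3-[(tert-butyldimethylsilyl)oxy]-2-[3,4,5-tris(benzyloxy)phenyl]chroman-4-one | c1ccccc1COc1ccc2c(c1)O[C@H](c1cc(OCc3ccccc3)c(OCc3ccccc3)c(OCc3ccccc3)c1)[C@@H](O[Si](C)(C)C(C)(C)C)C2=O | intermediate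
20 | C8 aryllithium of 16 | [Li]c1c(OCc2ccccc2)cc(OCc2ccccc2)c2c1O[C@H](c1cc(OCc3ccccc3)c(OCc3ccccc3)c(OCc3ccccc3)c1)[C@H](O[Si](C)(C)C(C)(C)C)C2 | intermediate
21 | tertiary alcohol: 4-aryl-4-hydroxy adduct of 20 and 19 (upper unit 2R,3R; lower unit 2R,3R; either C4 epimer) | c1ccccc1COc1ccc2c(c1)O[C@H](c1cc(OCc3ccccc3)c(OCc3ccccc3)c(OCc3ccccc3)c1)[C@@H](O[Si](C)(C)C(C)(C)C)C2(O)c1c(OCc2ccccc2)cc(OCc2ccccc2)c2c1O[C@H](c1cc(OCc3ccccc3)c(OCc3ccccc3)c(OCc3ccccc3)c1)[C@H](O[Si](C)(C)C(C)(C)C)C2 | intermediate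
22 | 4-arylflavan-4-yl cation from 21 | c1ccccc1COc1ccc2c(c1)O[C@H](c1cc(OCc3ccccc3)c(OCc3ccccc3)c(OCc3ccccc3)c1)[C@@H](O[Si](C)(C)C(C)(C)C)[C+]2c1c(OCc2ccccc2)cc(OCc2ccccc2)c2c1O[C@H](c1cc(OCc3ccccc3)c(OCc3ccccc3)c(OCc3ccccc3)c1)[C@H](O[Si](C)(C)C(C)(C)C)C2 | intermediate
23 | bis-TBS nona-O-benzyl dimer (upper unit 2R,3S,4R; lower unit 2R,3R; 3,4-cis) | c1ccccc1COc1ccc2c(c1)O[C@H](c1cc(OCc3ccccc3)c(OCc3ccccc3)c(OCc3ccccc3)c1)[C@@H](O[Si](C)(C)C(C)(C)C)[C@H]2c1c(OCc2ccccc2)cc(OCc2ccccc2)c2c1O[C@H](c1cc(OCc3ccccc3)c(OCc3ccccc3)c(OCc3ccccc3)c1)[C@H](O[Si](C)(C)C(C)(C)C)C2 | intermediate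
24 | nona-O-benzyl dimer diol (upper unit 2R,3S,4R; lower unit 2R,3R) | c1ccccc1COc1ccc2c(c1)O[C@H](c1cc(OCc3ccccc3)c(OCc3ccccc3)c(OCc3ccccc3)c1)[C@@H](O)[C@H]2c1c(OCc2ccccc2)cc(OCc2ccccc2)c2c1O[C@H](c1cc(OCc3ccccc3)c(OCc3ccccc3)c(OCc3ccccc3)c1)[C@H](O)C2 | intermediate
25 | CNP0275321.4, robinetinidol-(4β→8)-epigallocatechin | Oc1ccc2c(c1)O[C@H](c1cc(O)c(O)c(O)c1)[C@@H](O)[C@H]2c1c(O)cc(O)c2c1O[C@H](c1cc(O)c(O)c(O)c1)[C@H](O)C2 | target

**Step count and risks**

Total steps: 17. Longest linear sequence: 15 steps (steps 1–11, then 14–17); steps 12–13 are the second branch.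

Step 5. The risk is that hydride transfer to C4 is slowed by the electron-rich ring D, so that Lewis-acid cleavage of the O1 benzylic ether, or hydride donation from the C5 benzyloxy group, competes. The fallback sets out from aldehyde 5. It would be condensed with Meldrum's acid (pyrrolidinium acetate, benzene, 25 °C) to 5-arylidene Meldrum's acid F1, the strongest acceptor of this reaction class. F1 should undergo the same hydride shift and ring closure on gentle warming with little or no Sc(OTf)3, to give the spiro Meldrum's acid chroman F2. Heating in aqueous pyridine should open the dioxanedione with loss of acetone and CO2 to the chroman-3-carboxylic acid F3. Coupling with N,O-dimethylhydroxylamine (EDC) gives the Weinreb amide F4, and MeMgBr converts F4 into methyl ketone 11, where the route resumes at step 7.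

Step 10. The risk is that racemisation at C2 lags behind hydrogenation, or that the catalyst discriminates the two enantiomers of the ketone poorly, which erodes enantiomeric purity. The fallback sets out from ketone 14. Reduction with LiBH(s-Bu)3 (THF, −78 °C) should occur anti to the C2 aryl group and give the racemic 2,3-cis alcohol F5. Esterification with (S)-O-methylmandelic acid (DCC, DMAP) gives the diastereomeric esters, the (2R,3R) ester F6 and the (2S,3S) ester F7, which are separated by chromatography. Methanolysis of F6 (K2CO3, MeOH) returns to alcohol 15.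

Step 15. The risk is poor facial selectivity of hydride delivery to the C4 cation, or acid-induced loss of silyl groups before reduction.

Further compounds
F1 | step 5 | 5-[(4,6-bis(benzyloxy)-3-bromo-2-{[3,4,5-tris(benzyloxy)phenyl]methoxy}phenyl)methylidene]-2,2-dimethyl-1,3-dioxane-4,6-dione | CC1(C)OC(=O)C(=Cc2c(OCc3cc(OCc4ccccc4)c(OCc4ccccc4)c(OCc4ccccc4)c3)c(Br)c(OCc3ccccc3)cc2OCc2ccccc2)C(=O)O1
F2 | step 5 | spiro[chromane-3,5'-(2',2'-dimethyl-1',3'-dioxane-4',6'-dione)] carrying 5,7-bis(benzyloxy), 8-bromo and 2-[3,4,5-tris(benzyloxy)phenyl] (racemic) | CC1(C)OC(=O)C2(Cc3c(OCc4ccccc4)cc(OCc4ccccc4)c(Br)c3OC2c2cc(OCc3ccccc3)c(OCc3ccccc3)c(OCc3ccccc3)c2)C(=O)O1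
F3 | step 5 | 5,7-bis(benzyloxy)-8-bromo-2-[3,4,5-tris(benzyloxy)phenyl]chromane-3-carboxylic acid (racemic; both C3 epimers) | OC(=O)C1Cc2c(OCc3ccccc3)cc(OCc3ccccc3)c(Br)c2OC1c1cc(OCc2ccccc2)c(OCc2ccccc2)c(OCc2ccccc2)c1
F4 | step 5 | 5,7-bis(benzyloxy)-8-bromo-N-methoxy-N-methyl-2-[3,4,5-tris(benzyloxy)phenyl]chromane-3-carboxamide (racemic; both C3 epimers) | CON(C)C(=O)C1Cc2c(OCc3ccccc3)cc(OCc3ccccc3)c(Br)c2OC1c1cc(OCc2ccccc2)c(OCc2ccccc2)c(OCc2ccccc2)c1
F5 | step 10 | racemic 2,3-cis-5,7-bis(benzyloxy)-8-bromo-2-[3,4,5-tris(benzyloxy)phenyl]chroman-3-ol (2R,3R and 2S,3S) | Brc1c(OCc2ccccc2)cc(OCc2ccccc2)c2c1O[C@H](c1cc(OCc3ccccc3)c(OCc3ccccc3)c(OCc3ccccc3)c1)[C@H](O)C2.Brc1c(OCc2ccccc2)cc(OCc2ccccc2)c2c1O[C@@H](c1cc(OCc3ccccc3)c(OCc3ccccc3)c(OCc3ccccc3)c1)[C@@H](O)C2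
F6 | step 10 | (2R,3R)-5,7-bis(benzyloxy)-8-bromo-2-[3,4,5-tris(benzyloxy)phenyl]chroman-3-yl (S)-methoxy(phenyl)acetate | Brc1c(OCc2ccccc2)cc(OCc2ccccc2)c2c1O[C@H](c1cc(OCc3ccccc3)c(OCc3ccccc3)c(OCc3ccccc3)c1)[C@H](OC(=O)[C@@H](OC)c1ccccc1)C2
F7 | step 10 | (2S,3S)-5,7-bis(benzyloxy)-8-bromo-2-[3,4,5-tris(benzyloxy)phenyl]chroman-3-yl (S)-methoxy(phenyl)acetate | Brc1c(OCc2ccccc2)cc(OCc2ccccc2)c2c1O[C@@H](c1cc(OCc3ccccc3)c(OCc3ccccc3)c(OCc3ccccc3)c1)[C@@H](OC(=O)[C@@H](OC)c1ccccc1)C2
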